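**Compound numbers.** 1–6 are the ring A series (1 isovanillin, 6 the aryl bromide). 7–13 are the ring C/D series (7 3,4-dihydroxybenzaldehyde, 11 4-fluorobenzaldehyde, 13 the styrene). 14–17 are open-chain four-ring intermediates, 18 is the macrolactone, 19 the macrocyclic aryloxydiene, 20 ethynyl p-tolyl sulfone, 21 the cycloadduct, 22 the dibenzyl ether and 23 the target.

## The problem

The target 23 is an achiral 18-membered cyclophane of the bis(bibenzyl) type. Four benzene rings are joined in a circle by two diaryl ether oxygens (ring A–O–ring B and ring C–O–ring D) and two CH2CH2 bridges (ring B–ring C and ring D–ring A). There is no stereocentre, so the synthesis has to solve only ring construction and substitution pattern, and no centre is available to control another. Ring A is the hard part: it carries four contiguous substituents (OMe, O-aryl, CH2CH2, OH), and its ether oxygen lies between the methoxy group and the bridge carbon. The corresponding phenol is therefore a 2,6-disubstituted, electron-rich nucleophile that couples poorly with aryl halides. The large ring has to be closed while the chain is still flexible, because the finished cyclophane is conformationally tight. The two free phenols, one of them para to OMe and thus easily oxidised to a quinone, and the native methyl ether, which must stay distinct from every protecting group, exclude strong oxidants and Lewis acidic ether cleavage late in the route. The enabling feature is ring B: it is meta-disubstituted, with the ether oxygen on C1, the bridge on C3 and hydrogen on C2, C4, C5 and C6. C1–C3 can therefore be read as the carbonyl, α- and β-carbon of an aryl enoate whose ester oxygen is the future ether oxygen, and C4–C6 as unsubstituted carbons from a methylene reagent and a traceless acetylene equivalent.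

## Retrosynthesis

**23 ⇒ 22.** The two phenolic O–H bonds are traced back to O–benzyl bonds. Benzyl is preferred to isopropyl or a second methyl ether because its removal by hydrogenolysis is neutral and cannot touch the native OMe or the diaryl ethers. The price is that no catalytic hydrogenation may be used earlier, which shapes the choices below. 22 differs from the target only by two benzyl groups.

**22 ⇒ 21.** Ring B is de-aromatised by adding back the elements of p-toluenesulfinic acid, so that C3 becomes sp3 and C4 carries a sulfonyl group. A sulfone is chosen over an ester or ketone as the activating group because it leaves under base and needs no separate removal. The forward step only asks for an elimination driven by aromatisation.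

**21 ⇒ 19 + 20.** The C3–C4 and C5–C6 bonds of ring B are cut in a retro-Diels–Alder sense. Cutting here, and not at the ring A–O bond, avoids any coupling at the hindered phenol, since the oxygen is already attached to what becomes C1. The precursor 19 has three aromatic rings and an (E)-2-aryloxy-1,3-diene in the 18-membered ring, and 20 is commercial. The forward reaction must give clean (4+2) addition on an s-cis diene; regiochemistry is free.

**19 ⇒ 18.** The exocyclic C=CH2 of the enol ether is replaced by C=O, which turns the aryl dienyl ether into an aryl enoate lactone. This is the point of the plan, since the ether oxygen is now an ester oxygen. The forward step is a Tebbe methylenation, which must tolerate an aryl ester and a conjugated alkene and give a product that is handled without acid.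

**18 ⇒ 17 ⇒ 16.** The lactone is opened at the Cα=Cβ bond (intramolecular Horner–Wadsworth–Emmons reaction) and then at the ester C–O bond (phosphonoacetylation of the ring A phenol). Ring closure at the alkene is preferred to macrolactonisation, because it places the entropically costly step at an unhindered aldehyde and leaves the hindered oxygen to a simple acylation. The hydroxy aldehyde 16 is an open chain of three aryl rings. The forward olefination must be E-selective and must win against oligomerisation.

**16 ⇒ 15 ⇒ 13 + 6.** Both masks of 16 (MOM on the ring A phenol, dioxolane on the aldehyde) are acetals and fall in one acid step from 15. 15 is cut at the ring A aryl–CH2 bond into the aryl bromide 6 and the styrene 13, to be joined by hydroboration and B-alkyl Suzuki–Miyaura coupling. This sp3–sp2 coupling is preferred to a Wittig/stilbene or alkyne route because it gives the saturated bridge directly, with no reduction next to benzyl ethers. The forward step must engage a di-ortho-oxygenated aryl bromide.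

**13 ⇒ 12 ⇒ 10 + 11; 10 ⇒ 9 ⇒ 8 ⇒ 7.** The styrene comes from aldehyde 12 by methylenation, and 12 from the phenol 10 and 11 by SNAr at the unhindered ring C–O–ring D ether. The three-carbon chain of 10 is traced through the alkene 9 to 8 by a two-carbon Wittig homologation that installs the aldehyde oxidation level already masked, followed by diimide reduction. 8 comes from 7 by benzylation of the more acidic 4-OH. Building the chain before the SNAr keeps the two aldehydes of the C/D unit distinct at all times.

**6 ⇒ 5 ⇒ 3 ⇒ 2 ⇒ 1.** The benzyl ether oxygen of 6 is traced to the formyl carbon of isovanillin (Baeyer–Villiger oxidation of 3), and the bromine to bromination of 1 between OH and CHO. The native phenol of 1 becomes the future ether oxygen and is carried as a MOM ether. Isovanillin already holds OMe and OH in the right relation, and its only free position ortho to OH next to CHO is where the bridge must go. 2 and 8 are also commercial, which could save two steps.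

## Roads not taken

**Alternative 1:** The cut is the ring C carbon–oxygen bond of the C–O–D ether. In the forward direction the open-chain bisphenol A1, in which ring C is a 2,6-dibromophenol and ring D a 2,6-dichlorophenol, would be oxidised with Tl(NO3)3. The ring D oxygen adds to an ortho carbon of the oxidised ring C, and zinc reduction restores the phenol and gives the macrocycle A2.
- Merits: it closes the 18-membered ring and an ether in one biomimetic operation, gives the ortho-oxygenated pattern of ring C directly, and belongs to a reaction type with precedent for macrocyclic diaryl ethers. In that respect it is less speculative than the cycloaddition chosen here.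
- Weak points: it needs four halogens as blocking and directing groups and their later removal, a stoichiometric toxic thallium oxidant, and discrimination between two similar phenols. Above all it closes the easy ether, which SNAr gives in one step, and leaves the hindered ring A–O–ring B ether to a conventional coupling in the making of A1.
- Comparison: the chosen plan sets against its better precedent an acylation at the congested oxygen and no halogen on/off steps.

**Alternative 2:** The cut is the ring A carbon–oxygen bond. Ring A is made the electrophile as the 3-bromo-4,4-dimethoxycyclohexadienone in A3. The ring B phenoxide adds to the bromine-bearing β-carbon and expels bromide, closing the macrocycle to the aryloxy quinone monoketal A4. Reduction would then return ring A with OMe and OH para to each other.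
- Merits: it attacks the hindered ether directly by reversing polarity, buys ring B as a simple 3-hydroxyphenyl unit, and delivers the OMe/OH pattern of ring A without a protecting group. In those points it is at least as economical as the chosen plan.
- Weak points: the monoketal must be made by oxidising a phenol in the presence of two other electron-rich rings. It is acid-labile and offers a second, unsubstituted β-carbon to the phenoxide. The substitution takes place at a fully substituted alkene carbon next to the bridge and doubles as the macrocyclisation. Re-aromatisation can eject the aryloxide instead of methoxide.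
- Comparison: the chosen plan separates ring closure (an olefination remote from the congested site) from ether formation and uses a neutral thermal C–C bond formation.

**Alternative 3:** Two carbon–carbon bonds of ring D are cut. In A5 an aryl ethynyl ether on ring C and a 5-acyl-2-pyrone tethered to ring A would undergo intramolecular (4+2) addition across C3 and C6 of the pyrone. Loss of CO2 gives the macrocyclic aryl ketone A6.
- Merits: one irreversible step makes ring D and the macrocycle, donor and acceptor are regiochemically matched, and the ketone could fall in the final hydrogenolysis. On paper it is more step-economic at the ring-closing stage than the chosen plan.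
- Weak points: the sophisticated step builds the unhindered C–O–D ether, while the hindered A–O–B ether still needs a classical coupling. Aryl ethynyl ethers are thermally and hydrolytically fragile at the temperatures pyrone cycloadditions need. The cycloaddition has to span an 18-membered transition state at high dilution.
- Comparison: the chosen plan spends its annulation on the ether that is actually difficult, and runs it intermolecularly with an excess of a reactive dienophile on a preformed ring.

Key step: step 15

Remark on the chemistry: the target has no stereocentre; 9 is carried as an E/Z mixture and 21 as a racemate, and both elements are erased (steps 7 and 16).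

## Route

Step 1
Reactants: 1 isovanillin (3-hydroxy-4-methoxybenzaldehyde)
Product: 2 2-bromo-3-hydroxy-4-methoxybenzaldehyde
Conditions: Br2, NaOAc, Fe powder (cat.), AcOH, rt
Reagents that add atoms: bromine, BrBr
Why: Electrophilic aromatic bromination; under these buffered conditions the free 3-OH directs the halogen to C2 between OH and CHO, a known selectivity for isovanillin, which places the handle where the ring A–CH2 bond is needed.

Step 2
Reactants: 2 2-bromo-3-hydroxy-4-methoxybenzaldehyde
Product: 3 2-bromo-4-methoxy-3-(methoxymethoxy)benzaldehyde
Conditions: MOMCl, i-Pr2NEt, CH2Cl2, 0 °C to rt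
Reagents that add atoms: chloromethyl methyl ether, COCCl
Why: O-Alkylation of the phenol (MOM ether formation); MOM is small enough for the flanked oxygen, orthogonal to benzyl, stable to peracid, base, borane and palladium, and leaves in the same acid step as the dioxolane (step 11).

Step 3
Reactants: 3 2-bromo-4-methoxy-3-(methoxymethoxy)benzaldehyde
Product: 5 2-bromo-4-methoxy-3-(methoxymethoxy)phenol, via aryl formate 4 (not isolated)
Conditions: mCPBA, CH2Cl2, 0 °C to rt; then K2CO3 (cat.), MeOH, rt
Reagents that add atoms: 3-chloroperoxybenzoic acid, OOC(=O)c1cccc(Cl)c1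
Why: Baeyer–Villiger (Dakin-type) oxidation; the para-methoxy group makes the aryl group migrate in preference to hydride, and the formate 4 is methanolysed in the same flask, turning the formyl carbon into the oxygen that ends as the free para-OH of ring A.

Step 4
Reactants: 5 2-bromo-4-methoxy-3-(methoxymethoxy)phenol
Product: 6 1-(benzyloxy)-2-bromo-4-methoxy-3-(methoxymethoxy)benzene
Conditions: BnBr, K2CO3, DMF, rt
Reagents that add atoms: benzyl bromide, BrCc1ccccc1
Why: Williamson ether synthesis on the new, singly flanked phenol; it fixes the benzyl group on the oxygen that is to be freed last.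

Step 5
Reactants: 7 3,4-dihydroxybenzaldehyde
Product: 8 4-(benzyloxy)-3-hydroxybenzaldehyde
Conditions: BnCl, NaHCO3, NaI (cat.), DMF, 40 °C
Reagents that add atoms: benzyl chloride, ClCc1ccccc1
Why: Regioselective Williamson benzylation; the weak base deprotonates only the 4-OH, which is more acidic through conjugation with the para-formyl group, a known selectivity for this catechol aldehyde.

Step 6
Reactants: 8 4-(benzyloxy)-3-hydroxybenzaldehyde
Product: 9 2-(benzyloxy)-5-[2-(1,3-dioxolan-2-yl)ethenyl]phenol (E/Z mixture)
Conditions: (1,3-dioxolan-2-ylmethyl)triphenylphosphonium bromide, t-BuOK (2.3 equiv), THF, 0 °C to rt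
Reagents that add atoms: (1,3-dioxolan-2-ylmethyl)triphenylphosphonium bromide, [Br-].C1COC(C[P+](c2ccccc2)(c2ccccc2)c2ccccc2)O1
Why: Wittig reaction with a masked formylmethyl ylide; it adds the two chain carbons with the aldehyde oxidation level already protected, the extra base covers the phenol, and the alkene geometry is irrelevant because the double bond is reduced next.

Step 7
Reactants: 9 2-(benzyloxy)-5-[2-(1,3-dioxolan-2-yl)ethenyl]phenol
Product: 10 2-(benzyloxy)-5-[2-(1,3-dioxolan-2-yl)ethyl]phenol
Conditions: TsNHNH2, NaOAc, DME/H2O, reflux
Reagents that add atoms: none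
Why: Diimide reduction; concerted syn transfer of H2 saturates the nonpolar C=C and cannot cleave the benzyl ether, while the acetate buffer protects the dioxolane.

Step 8
Reactants: 10 2-(benzyloxy)-5-[2-(1,3-dioxolan-2-yl)ethyl]phenol; 11 4-fluorobenzaldehyde
Product: 12 4-{2-(benzyloxy)-5-[2-(1,3-dioxolan-2-yl)ethyl]phenoxy}benzaldehyde
Conditions: K2CO3, DMF, 110 °C
Reagents that add atoms: none
Why: Nucleophilic aromatic substitution; the para-formyl group activates fluoride displacement by the phenoxide, and the dioxolane keeps the ring C aldehyde distinct from the new ring D aldehyde.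

Step 9
Reactants: 12 4-{2-(benzyloxy)-5-[2-(1,3-dioxolan-2-yl)ethyl]phenoxy}benzaldehyde
Product: 13 2-{2-[4-(benzyloxy)-3-(4-ethenylphenoxy)phenyl]ethyl}-1,3-dioxolane
Conditions: Ph3PCH3Br, t-BuOK, THF, 0 °C to rt
Reagents that add atoms: methyltriphenylphosphonium bromide, [Br-].C[P+](c1ccccc1)(c1ccccc1)c1ccccc1
Why: Wittig methylenation; it converts the aldehyde into the terminal alkene needed for hydroboration, and acetal and ethers are inert to the ylide.

Step 10
Reactants: 13 2-{2-[4-(benzyloxy)-3-(4-ethenylphenoxy)phenyl]ethyl}-1,3-dioxolane; 6 1-(benzyloxy)-2-bromo-4-methoxy-3-(methoxymethoxy)benzene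
Product: 15 2-{2-[4-(benzyloxy)-3-(4-{2-[6-(benzyloxy)-3-methoxy-2-(methoxymethoxy)phenyl]ethyl}phenoxy)phenyl]ethyl}-1,3-dioxolane, via alkylborane 14 (not isolated)
Conditions: 9-BBN, THF, 0 °C to rt; then 6, Pd(OAc)2, SPhos, aq. K3PO4, THF/DMF, 65 °C
Reagents that add atoms: none
Why: Hydroboration followed by B-alkyl Suzuki–Miyaura coupling; 9-BBN adds anti-Markovnikov to the styrene, and the bulky electron-rich phosphine lets zerovalent palladium insert into the di-ortho-oxygenated aryl bromide. The bridge forms at its final oxidation level, so no alkene has to be reduced beside benzyl ethers.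

Step 11
Reactants: 15 2-{2-[4-(benzyloxy)-3-(4-{2-[6-(benzyloxy)-3-methoxy-2-(methoxymethoxy)phenyl]ethyl}phenoxy)phenyl]ethyl}-1,3-dioxolane
Product: 16 3-[4-(benzyloxy)-3-(4-{2-[6-(benzyloxy)-2-hydroxy-3-methoxyphenyl]ethyl}phenoxy)phenyl]propanal
Conditions: 3 M aq. HCl, THF, 45 °C
Reagents that add atoms: water, O
Why: Acid-catalysed hydrolysis of both acetals (MOM ether and dioxolane) in one operation; benzyl, methyl and diaryl ethers are stable, so the ring A phenol and the aldehyde are freed together.

Step 12
Reactants: 16 3-[4-(benzyloxy)-3-(4-{2-[6-(benzyloxy)-2-hydroxy-3-methoxyphenyl]ethyl}phenoxy)phenyl]propanal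
Product: 17 3-(benzyloxy)-2-[2-(4-{2-(benzyloxy)-5-(3-oxopropyl)phenoxy}phenyl)ethyl]-6-methoxyphenyl 2-(diethoxyphosphoryl)acetate
Conditions: (EtO)2P(O)CH2CO2H, DCC, DMAP (cat.), CH2Cl2, 0 °C to rt
Reagents that add atoms: diethylphosphonoacetic acid, CCOP(=O)(OCC)CC(=O)O
Why: Steglich esterification; acyl transfer to oxygen is little affected by the two ortho substituents that defeat aryl coupling at this phenol, and the aliphatic aldehyde is a spectator.

Step 13
Reactants: 17 3-(benzyloxy)-2-[2-(4-{2-(benzyloxy)-5-(3-oxopropyl)phenoxy}phenyl)ethyl]-6-methoxyphenyl 2-(diethoxyphosphoryl)acetate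
Product: 18 18-membered (E)-enoate lactone (ring A oxygen acylated by the (E)-CH=CH–CH2CH2 chain of ring C; both benzyl ethers retained)
Conditions: LiCl, i-Pr2NEt, MeCN, rt, slow addition, ca. 1 mM
Reagents that add atoms: none
Why: Intramolecular Horner–Wadsworth–Emmons reaction under Masamune–Roush conditions; lithium chelation allows an amine base that spares the enolisable aldehyde and the aryl ester, high dilution favours the 18-membered ring, and the stabilised phosphonate gives the E alkene.

Step 14
Reactants: 18 18-membered (E)-enoate lactone
Product: 19 macrocyclic (E)-2-aryloxy-1,3-diene (lactone C=O replaced by C=CH2)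
Conditions: Cp2Ti(CH2)(Cl)AlMe2 (toluene solution), pyridine, THF, −40 °C to rt; aq. NaOH quench; basic Al2O3
Reagents that add atoms: Tebbe reagent Cp2Ti(CH2)(Cl)AlMe2, C[Al](C)C[Ti](Cl)(C1C=CC=C1)C1C=CC=C1
Why: Tebbe methylenation; the titanium methylidene adds to the ester C=O and cycloreverts to the enol ether under non-basic conditions. The reaction is known for aryl esters and for enoates (which give 2-alkoxydienes), and the conjugated alkene and the ethers are not touched.

Step 15
Reactants: 19 macrocyclic (E)-2-aryloxy-1,3-diene; 20 ethynyl p-tolyl sulfone
Product: 21 macrocyclic 1-aryloxycyclohexa-1,4-dienyl sulfone (racemic; sulfonyl on the ring carbon next to the sp3 CH that carries the CH2CH2 chain)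
Conditions: toluene, BHT (cat.), 80 °C, acid-free glassware
Reagents that add atoms: none
Why: Proposed new method: the closest known reaction type is the Diels–Alder addition of 2-alkoxy- and 2-silyloxy-1,3-dienes to ethynyl p-tolyl sulfone as an acetylene equivalent; here the diene is an aryl enol ether held in an 18-membered ring. The mechanism should be a concerted, asynchronous, normal-electron-demand (4+2) addition in which the aryloxy donor raises the diene HOMO and puts its largest coefficient on the exocyclic CH2, which bonds to the sulfone β-carbon while the chain-bearing terminus bonds to the α-carbon. The six-membered ring closes by intermolecular cycloaddition across the diene termini, so it is annulated onto three contiguous atoms of the existing macrocycle and spans them in the meta fashion of ring B; no new large ring has to form. The one new stereocentre (the sp3 CH carrying the CH2CH2 chain) forms without a controlling element, as a racemate, and is erased in step 16. The selectivity needed is (4+2) over (2+2) addition of the enol ether to the alkyne and over oligomerisation; it rests on the E alkene, which lets the ring hold the diene in an extended s-cis form, and on the matched donor–acceptor pairing. Regiochemistry does not matter, because either adduct loses the sulfonyl group on aromatisation. Neutral, acid-free conditions protect the enol ether.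

Step 16
Reactants: 21 macrocyclic 1-aryloxycyclohexa-1,4-dienyl sulfone
Product: 22 O,O'-dibenzyl ether of the target (ring B aromatic)
Conditions: DBU, toluene, 80 °C (crude 21 used directly)
Reagents that add atoms: none
Why: Base-mediated aromatisation by E1cB loss of p-toluenesulfinate; DBU removes a doubly allylic ring proton, the dienyl anion shifts so that the sulfonyl carbon becomes sp3, and sulfinate leaves as the benzene ring forms. This is the established way to use a sulfonyl alkyne as an acetylene equivalent in arene synthesis.

Step 17
Reactants: 22 O,O'-dibenzyl ether of the target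
Product: 23 target compound CNP0179896.0
Conditions: H2 (1 atm), Pd/C, EtOAc/MeOH, rt
Reagents that add atoms: none
Why: Catalytic hydrogenolysis of the two benzyl aryl ethers; the methyl ether, the diaryl ethers and the saturated bridges are inert, so the only change is release of the two phenols.

## Compound list

1 | isovanillin (3-hydroxy-4-methoxybenzaldehyde) | COc1ccc(C=O)cc1O | starting material
2 | 2-bromo-3-hydroxy-4-methoxybenzaldehyde | COc1ccc(C=O)c(Br)c1O | intermediate
3 | 2-bromo-4-methoxy-3-(methoxymethoxy)benzaldehyde | COCOc1c(OC)ccc(C=O)c1Br | intermediate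
4 | 2-bromo-4-methoxy-3-(methoxymethoxy)phenyl formate (not isolated) | COCOc1c(OC)ccc(OC=O)c1Br | intermediate
5 | 2-bromo-4-methoxy-3-(methoxymethoxy)phenol | COCOc1c(OC)ccc(O)c1Br | intermediate
6 | 1-(benzyloxy)-2-bromo-4-methoxy-3-(methoxymethoxy)benzene | COCOc1c(OC)ccc(OCc2ccccc2)c1Br | intermediate
7 | 3,4-dihydroxybenzaldehyde | O=Cc1ccc(O)c(O)c1 | starting material
8 | 4-(benzyloxy)-3-hydroxybenzaldehyde | O=Cc1ccc(OCc2ccccc2)c(O)c1 | intermediate
9 | 2-(benzyloxy)-5-[2-(1,3-dioxolan-2-yl)ethenyl]phenol (E/Z mixture, geometry not defined) | Oc1cc(C=CC2OCCO2)ccc1OCc1ccccc1 | intermediate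
10 | 2-(benzyloxy)-5-[2-(1,3-dioxolan-2-yl)ethyl]phenol | Oc1cc(CCC2OCCO2)ccc1OCc1ccccc1 | intermediate
11 | 4-fluorobenzaldehyde | O=Cc1ccc(F)cc1 | starting material
12 | 4-{2-(benzyloxy)-5-[2-(1,3-dioxolan-2-yl)ethyl]phenoxy}benzaldehyde | O=Cc1ccc(Oc2cc(CCC3OCCO3)ccc2OCc2ccccc2)cc1 | intermediate
13 | 2-{2-[4-(benzyloxy)-3-(4-ethenylphenoxy)phenyl]ethyl}-1,3-dioxolane | C=Cc1ccc(Oc2cc(CCC3OCCO3)ccc2OCc2ccccc2)cc1 | intermediate
14 | 9-{2-[4-(2-(benzyloxy)-5-(2-(1,3-dioxolan-2-yl)ethyl)phenoxy)phenyl]ethyl}-9-borabicyclo[3.3.1]nonane (not isolated) | C1CCC2CCCC1B2CCc1ccc(Oc2cc(CCC3OCCO3)ccc2OCc2ccccc2)cc1 | intermediate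
15 | 2-{2-[4-(benzyloxy)-3-(4-{2-[6-(benzyloxy)-3-methoxy-2-(methoxymethoxy)phenyl]ethyl}phenoxy)phenyl]ethyl}-1,3-dioxolane | COCOc1c(OC)ccc(OCc2ccccc2)c1CCc1ccc(Oc2cc(CCC3OCCO3)ccc2OCc2ccccc2)cc1 | intermediate
16 | 3-[4-(benzyloxy)-3-(4-{2-[6-(benzyloxy)-2-hydroxy-3-methoxyphenyl]ethyl}phenoxy)phenyl]propanal | COc1ccc(OCc2ccccc2)c(CCc2ccc(Oc3cc(CCC=O)ccc3OCc3ccccc3)cc2)c1O | intermediate
17 | 3-(benzyloxy)-2-[2-(4-{2-(benzyloxy)-5-(3-oxopropyl)phenoxy}phenyl)ethyl]-6-methoxyphenyl 2-(diethoxyphosphoryl)acetate | CCOP(=O)(OCC)CC(=O)Oc1c(OC)ccc(OCc2ccccc2)c1CCc1ccc(Oc2cc(CCC=O)ccc2OCc2ccccc2)cc1 | intermediate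
18 | 18-membered (E)-enoate lactone, dibenzyl ether (aryl ester of the ring A phenol with the (E)-pent-2-enoate chain on ring C) | COc1ccc(OCc3ccccc3)c2c1OC(=O)/C=C/CCc1ccc(OCc3ccccc3)c(c1)Oc1ccc(cc1)CC2 | intermediate
19 | macrocyclic (E)-2-aryloxy-1,3-diene, dibenzyl ether | COc1ccc(OCc3ccccc3)c2c1OC(=C)/C=C/CCc1ccc(OCc3ccccc3)c(c1)Oc1ccc(cc1)CC2 | intermediate
20 | ethynyl p-tolyl sulfone | C#CS(=O)(=O)c1ccc(C)cc1 | starting material
21 | macrocyclic 1-aryloxycyclohexa-1,4-dienyl p-tolyl sulfone (racemic) | COc1ccc(OCc3ccccc3)c2c1OC1=CC(C(=CC1)S(=O)(=O)c1ccc(C)cc1)CCc1ccc(OCc3ccccc3)c(c1)Oc1ccc(cc1)CC2 | intermediate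
22 | O,O'-dibenzyl ether of the target | COc1ccc(OCc3ccccc3)c2c1Oc1cccc(c1)CCc1ccc(OCc3ccccc3)c(c1)Oc1ccc(cc1)CC2 | intermediate
23 | CNP0179896.0 (achiral) | COc1ccc(O)c2c1Oc1cccc(c1)CCc1ccc(O)c(c1)Oc1ccc(cc1)CC2 | target

## Step count and least certain steps

Total: 17 steps. Longest linear sequence: 13 steps (7 to 23, steps 5–17); the ring A branch (1 to 6, steps 1–4) joins in step 10.

**Step 15 (key step, proposed new method).**
- Most likely failures: acid-catalysed hydrolysis of the aryl enol ether before it reacts; (2+2) addition or oligomerisation of the electron-poor alkyne on the enol ether double bond; or slow reaction because transannular crowding keeps the diene from the s-cis form.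
- Fallback (known chemistry only): the annulation is given up and the ether is made by copper catalysis, accepting the hindered coupling the plan was designed to avoid. It sets out from 8 (with 11 and 6) and comes back at 22.
  - Acetalisation of 8 (ethylene glycol, TsOH, toluene, water separator) would give the acetal phenol F1.
  - SNAr with 11 would give the diaryl ether aldehyde F2, and Wittig methylenation the styrene F3.
  - 9-BBN would give the alkylborane F4, which is coupled with 6 as in step 10 to the MOM-protected bibenzyl F5.
  - Aqueous HCl would free the phenol aldehyde F6.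
  - Wittig reaction with the ylide of (3-bromobenzyl)triphenylphosphonium bromide would give the bromostilbene F7 (E/Z mixture), and diimide the bromo bibenzyl F8.
  - Intramolecular Ullmann etherification (CuI, picolinic acid, K3PO4, DMSO, high dilution) would close the ring A–O–ring B bond to 22.

**Step 13.**
- Most likely failures: oligomerisation in competition with ring closure, and base-induced fragmentation of the aryl phosphonoacetate (loss of the phenoxide through a ketene-type E1cB path).
- Fallback: the ring is closed by metathesis instead. It sets out from 16 and comes back at 18. Wittig methylenation of the aldehyde would give the butenyl phenol F9; acryloyl chloride and Et3N would give the aryl acrylate F10; ring-closing metathesis with the second-generation Grubbs catalyst (H2IMes)(PCy3)Cl2Ru=CHPh at high dilution would give 18.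

**Step 14.**
- Most likely failures: incomplete methylenation of the flanked aryl ester inside the ring, and hydrolytic loss of the aryloxydiene on work-up.
- Fallback: methylenation is moved to the open-chain stage and the ring is closed afterwards. It sets out from 16 by way of F9 and F10 (see step 13) and comes back at 19. Tebbe methylenation of the simple acrylate F10 with Cp2Ti(CH2)(Cl)AlMe2 would give the open-chain 2-aryloxybuta-1,3-diene F11. Diene–ene ring-closing metathesis with the same ruthenium catalyst, which can only engage the monosubstituted vinyl group, would give 19.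

**Step 16.**
- Most likely failures: hydrolysis of the cyclic enol ether, or expulsion of the ring A aryloxide instead of sulfinate from the dienyl anion; either would break the ether link.
- Fallback: the sulfonyl group is removed reductively and the ring is then dehydrogenated. It sets out from 21 and comes back at 22. Na(Hg) with Na2HPO4 in MeOH/THF would give the sulfone-free 1-aryloxycyclohexa-1,4-diene F12, and DDQ at rt would dehydrogenate it to 22.

## Further compounds

F1 | step 15 | 2-(benzyloxy)-5-(1,3-dioxolan-2-yl)phenol | Oc1cc(C2OCCO2)ccc1OCc1ccccc1
F2 | step 15 | 4-[2-(benzyloxy)-5-(1,3-dioxolan-2-yl)phenoxy]benzaldehyde | O=Cc1ccc(Oc2cc(C3OCCO3)ccc2OCc2ccccc2)cc1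
F3 | step 15 | 2-[4-(benzyloxy)-3-(4-ethenylphenoxy)phenyl]-1,3-dioxolane | C=Cc1ccc(Oc2cc(C3OCCO3)ccc2OCc2ccccc2)cc1
F4 | step 15 | 9-{2-[4-(2-(benzyloxy)-5-(1,3-dioxolan-2-yl)phenoxy)phenyl]ethyl}-9-borabicyclo[3.3.1]nonane | C1CCC2CCCC1B2CCc1ccc(Oc2cc(C3OCCO3)ccc2OCc2ccccc2)cc1
F5 | step 15 | 2-[4-(benzyloxy)-3-(4-{2-[6-(benzyloxy)-3-methoxy-2-(methoxymethoxy)phenyl]ethyl}phenoxy)phenyl]-1,3-dioxolane | COCOc1c(OC)ccc(OCc2ccccc2)c1CCc1ccc(Oc2cc(C3OCCO3)ccc2OCc2ccccc2)cc1
F6 | step 15 | 4-(benzyloxy)-3-(4-{2-[6-(benzyloxy)-2-hydroxy-3-methoxyphenyl]ethyl}phenoxy)benzaldehyde | COc1ccc(OCc2ccccc2)c(CCc2ccc(Oc3cc(C=O)ccc3OCc3ccccc3)cc2)c1O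
F7 | step 15 | 3-(benzyloxy)-2-[2-(4-{2-(benzyloxy)-5-[2-(3-bromophenyl)ethenyl]phenoxy}phenyl)ethyl]-6-methoxyphenol (E/Z mixture) | COc1ccc(OCc2ccccc2)c(CCc2ccc(Oc3cc(C=Cc4cccc(Br)c4)ccc3OCc3ccccc3)cc2)c1O
F8 | step 15 | 3-(benzyloxy)-2-[2-(4-{2-(benzyloxy)-5-[2-(3-bromophenyl)ethyl]phenoxy}phenyl)ethyl]-6-methoxyphenol | COc1ccc(OCc2ccccc2)c(CCc2ccc(Oc3cc(CCc4cccc(Br)c4)ccc3OCc3ccccc3)cc2)c1O
F9 | step 13 | 3-(benzyloxy)-2-[2-(4-{2-(benzyloxy)-5-(but-3-en-1-yl)phenoxy}phenyl)ethyl]-6-methoxyphenol | COc1ccc(OCc2ccccc2)c(CCc2ccc(Oc3cc(CCC=C)ccc3OCc3ccccc3)cc2)c1O
F10 | step 13 | 3-(benzyloxy)-2-[2-(4-{2-(benzyloxy)-5-(but-3-en-1-yl)phenoxy}phenyl)ethyl]-6-methoxyphenyl acrylate | C=CC(=O)Oc1c(OC)ccc(OCc2ccccc2)c1CCc1ccc(Oc2cc(CCC=C)ccc2OCc2ccccc2)cc1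
F11 | step 14 | 1-(benzyloxy)-3-(buta-1,3-dien-2-yloxy)-2-[2-(4-{2-(benzyloxy)-5-(but-3-en-1-yl)phenoxy}phenyl)ethyl]-4-methoxybenzene | C=CC(=C)Oc1c(OC)ccc(OCc2ccccc2)c1CCc1ccc(Oc2cc(CCC=C)ccc2OCc2ccccc2)cc1
F12 | step 16 | macrocyclic 1-aryloxycyclohexa-1,4-diene without sulfonyl group (racemic), dibenzyl ether | COc1ccc(OCc3ccccc3)c2c1OC1=CC(C=CC1)CCc1ccc(OCc3ccccc3)c(c1)Oc1ccc(cc1)CC2
A1 | alternative 1 | open-chain bisphenol with ring C as 2,6-dibromophenol and ring D as 2,6-dichlorophenol, ring A acetate | COc1ccc(OC(C)=O)c(CCc2cc(Cl)c(O)c(Cl)c2)c1Oc1cccc(CCc2cc(Br)c(O)c(Br)c2)c1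
A2 | alternative 1 | macrocyclic bromo dichloro diaryl ether, ring A acetate | COc1ccc(OC(C)=O)c2c1Oc1cccc(c1)CCc1cc(Br)c(O)c(c1)Oc1c(Cl)cc(cc1Cl)CC2
A3 | alternative 2 | open-chain 3-bromo-4,4-dimethoxycyclohexa-2,5-dienone with free ring B phenol | COC1(OC)C=CC(=O)C(CCc2ccc(Oc3cc(CCc4cccc(O)c4)ccc3OCc3ccccc3)cc2)=C1Br
A4 | alternative 2 | macrocyclic aryloxy quinone monoketal | COC1(OC)C=CC(=O)C2=C1Oc1cccc(c1)CCc1ccc(OCc3ccccc3)c(c1)Oc1ccc(cc1)CC2
A5 | alternative 3 | open-chain 5-acyl-2-pyrone tethered to a ring C aryl ethynyl ether | COc1ccc(OCc2ccccc2)c(CC(=O)C2=COC(=O)C=C2)c1Oc1cccc(CCc2ccc(OCc3ccccc3)c(OC#C)c2)c1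
A6 | alternative 3 | macrocyclic aryl ketone, dibenzyl ether | COc1ccc(OCc3ccccc3)c2c1Oc1cccc(c1)CCc1ccc(OCc3ccccc3)c(c1)Oc1ccc(cc1)C(=O)C2
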